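The runs were generated by integration for substances that don't exist; noise was put on by code.

In this closed flask the substrate charged stays in its forms, so by the steps listed target can grow by no more than the substrate and intermediates A, B and C still hold. For the flask, which is gamma continued to 3.0 d, I therefore asked how many half-lives that pool has had.

common to all: substrate 0.050 M
- gamma: partner 0.040 M; temperature 25 °C; the very flask that is asked about, followed so far
- delta: partner 0.040 M; temperature 20 °C; run made earlier
- flask: partner 0.0400 M; temperature 25 °C; time 3.0 d

| run | time / h | target / % | substrate / % |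
|---|---|---|---|
| gamma | 6.00 | 28.5 | 5.2 |
| gamma | 8.00 | 31.9 | 3.5 |
| gamma | 12.0 | 36.9 | 0.5 |
| gamma | 20.0 | 38.2 | 3.4 |
| gamma | 30.0 | 40.7 | 0.6 |
| gamma | 50.0 | 41.9 | 1.5 |
| gamma | 72.0 | 41.0 | 0 |
| delta | 6.00 | 18.3 | 13.4 |
| delta | 8.00 | 21.5 | 7.5 |
| delta | 12.0 | 26.7 | 4.5 |
| delta | 20.0 | 31.5 | 0.4 |
| delta | 30.0 | 34.1 | 0 |
| delta | 50.0 | 35.8 | 1.7 |
| delta | 72.0 | 35.3 | 0 |

(each reading ± 1 percentage point)

- Friday's: at 3.0 d take out 90% of the target then present, then wait 3.0 d
- Saturday's: at 3.0 d raise the temperature by 10 K, then wait 3.0 d
- Thursday's: at 3.0 d add partner, 50.0% of the amount charged, then wait 3.0 d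
- Wednesday's: change nothing and wait 3.0 d more

- target, in percent of the substrate first charged, at 3.0 d
- the option that brings most further target ("none" if no option brings more than 2 percentage points) (Friday's / Saturday's / Thursday's / Wednesday's / none)
- target present, with what was taken out counted in, in percent of the substrate first charged, after Friday's
- target present, with what was taken out counted in, in percent of the substrate first charged, after Thursday's

- percentages count the substrate that a species holds: one self-condensation product counts as two
- target taken out counts as made
- the numbers in the tables scatter with a standard deviation of 1 percentage point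
- what may be going on: substrate -> intermediate A; substrate -> intermediate B; partner + intermediate A -> target; intermediate B <-> intermediate C; intermediate C -> intermediate A; 2 substrate -> self-condensation product; intermediate C -> decomposed reagent
- additions bring no volume worth counting

I took the plateau P of gamma as the mean of its last two target readings, 41.4%, and the gap G = P − target as the measure of the pool still turning into target. Partner did not stop gamma, for its charge equals 80.0% of the substrate, more than P. Two times remained, the half-life h of the gap, read from its values at 6.00 h and 12.0 h, and the time t allowed: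

G = 13 percentage points, then 4.5 points

h = 6.00 h × ln(2) / ln(G ratio) = 3.98 h

t / h = 3.0 d / h = 18.1

This h, the half-life of the gap, is a reading and carries the scatter of 1 point. Carried on from 12.0 h, the gap at 3.0 d comes to 1.3 × 10⁻⁴ points, far under the 2 points an option needs. So I committed to P for now and after Friday's and Thursday's, and to "none" for best.

The forecast gave 41.5% for now, 41.7% after Friday's, 41.8% after Thursday's and none for best, on the ground that “the pool feeding the target has drained”.

The flask gave 40.0% for now, 40.0% after Friday's, 40.0% after Thursday's and none for best.

    substrate → intermediate A (k = 0.200 h⁻¹, Ea = 101 kJ mol⁻¹)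
    substrate → intermediate B (k = 0.160 h⁻¹, Ea = 100 kJ mol⁻¹)
    partner + intermediate A → target (k = 22.0 M⁻¹ h⁻¹, Ea = 60.0 kJ mol⁻¹)
    intermediate B ⇌ intermediate C (K = 15.0, k = 0.270 h⁻¹, Ea = 84.0 kJ mol⁻¹, ΔH = −36.0 kJ mol⁻¹)
    intermediate C → intermediate A (k = 0.180 h⁻¹, Ea = 91.0 kJ mol⁻¹)
    2 substrate → self-condensation product (k = 6.30 M⁻¹ h⁻¹, Ea = 60.0 kJ mol⁻¹)
    intermediate C → decomposed reagent (k = 0.410 h⁻¹, Ea = 95.0 kJ mol⁻¹)
    (constants at 25 °C)

At the 18.1 half-lives that my h of 3.98 h counts to 72.0 h, the flask holds intermediates A, B and C at 0%, 0% and 0%. The answer for now moves by 5 points at 9.65 h, which is 2.42 of those half-lives. The neighbour flask with 0.030 M of substrate, looked at after the same 72.0 h, holds intermediates A, B and C at 0%, 0% and 0%, with target at 47.3%.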